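**Plan**

- Retrosynthesis: cut the phenolic O–benzyl bond, then the C3–CH2Ar bond (lactone enolate alkylation). Next add a bond the target lacks, from C3 to the benzylic carbon on C4, giving a cyclopropane-fused lactone. Cut its C3–C4 and C3–C(benzylic) bonds together to reach an (E)-cinnamyl diazoacetate.
- Enabling feature: C3 lies alpha to the lactone C=O, so it can be the carbene carbon of a diazo ester. C4 carries a benzylic CH2 on an electron-rich aryl ring, so C4 and that carbon can be the two ends of a styrenyl alkene. The extra C3–C(benzylic) bond lies between an aryl donor and a carbonyl acceptor and is the cyclopropane bond that hydrogenolysis breaks.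
- Forward: allylic alcohol → bromoacetate → diazoacetate → carbene [2+1] closes the gamma-lactone (C3–C4) and the cyclopropane at once → hydrogenolysis removes the temporary bond → C3 benzylation → O-debenzylation.
- Stereochemistry: C4 comes from the chiral dirhodium carboxamidate catalyst in the cyclopropanation and is carried through untouched. C3 comes from enolate alkylation anti to the C4 substituent (trans).

Key step: step 4

Assumption: the facial sense of Rh2(4R-MPPIM)4 with the (E)-cinnamyl diazoacetate is taken to follow that of this catalyst family with allylic diazoacetates, which corresponds to the 5R bridgehead; if it were the opposite, Rh2(4S-MPPIM)4 would be used and nothing else would change.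

**Route**

Step 1
Reactants: 1 methyl (E)-3-(3,4-dimethoxyphenyl)acrylate
Product: 2 (E)-3-(3,4-dimethoxyphenyl)prop-2-en-1-ol
Conditions: i-Bu2AlH (2.5 equiv), CH2Cl2, −78 to 0 °C; aqueous KNaC4H4O6 work-up
Reagents that add atoms: none
Why: 1,2-reduction of a conjugated ester by i-Bu2AlH at low temperature should give the allylic alcohol and leave the (E)-alkene untouched.

Step 2
Reactants: 2 (E)-3-(3,4-dimethoxyphenyl)prop-2-en-1-ol
Product: 3 (E)-3-(3,4-dimethoxyphenyl)allyl bromoacetate
Conditions: BrCH2COBr (1.5 equiv), NaHCO3 (3 equiv), MeCN, 0 °C
Reagents that add atoms: bromoacetyl bromide, BrCC(=O)Br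
Why: O-acylation of the primary allylic alcohol by the acid bromide should be fast, and NaHCO3 takes up HBr so that the electron-rich cinnamyl system is not ionised.

Step 3
Reactants: 3 (E)-3-(3,4-dimethoxyphenyl)allyl bromoacetate
Product: 4 (E)-3-(3,4-dimethoxyphenyl)allyl diazoacetate
Conditions: TsNHNHTs (2 equiv), DBU (5 equiv), THF, 0 °C
Reagents that add atoms: N,N'-ditosylhydrazine, Cc1ccc(cc1)S(=O)(=O)NNS(=O)(=O)c1ccc(C)cc1
Why: N-alkylation of the bis-sulfonyl hydrazine by the bromoacetate, followed by DBU-induced loss of two sulfinate groups, is an established mild diazoacetate synthesis that an allylic ester should tolerate.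

Step 4
Reactants: 4 (E)-3-(3,4-dimethoxyphenyl)allyl diazoacetate
Product: 5 (1S,5R,6R)-6-(3,4-dimethoxyphenyl)-3-oxabicyclo[3.1.0]hexan-2-one
Conditions: Rh2(4R-MPPIM)4 (1 mol %; MPPIM = methyl 1-(3-phenylpropanoyl)-2-oxoimidazolidine-4-carboxylate ligand, divalent rhodium), CH2Cl2, reflux, slow addition of 4
Reagents that add atoms: none
Why: The dirhodium complex should decompose the diazo ester with loss of N2 to an electrophilic rhodium carbene, whose carbon (the future C3) adds in a concerted, asynchronous [2+1] fashion across the tethered (E)-alkene, forming the C3–C4 bond and the temporary C3–C(benzylic) bond together. The closest known reaction type is the enantioselective intramolecular cyclopropanation of allylic diazoacetates, trans-cinnamyl esters included, by chiral dirhodium carboxamidates. The gamma-lactone closes in the 5-exo sense by attack of the carbene carbon on the proximal alkene carbon, the cyclopropane closes in the 3-exo sense on the distal benzylic carbon, and the five-membered ring can only be cis-fused to the three-membered one. The absolute configuration of the two bridgeheads (C5 becomes C4 of the target) is set by the chiral carboxamidate ligands, whose ester groups flank the carbene and decide which alkene face can approach; the aryl-bearing C6 follows from stereospecific retention of the E geometry (aryl exo). The step needs cyclopropanation to win over carbene dimerisation, aromatic cycloaddition and C–H insertion, which should be secured by the electron-rich styrenyl alkene held five atoms from the carbene carbon, by the low electrophilicity of carboxamidate-bound carbenes and by slow addition.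

Step 5
Reactants: 5 (1S,5R,6R)-6-(3,4-dimethoxyphenyl)-3-oxabicyclo[3.1.0]hexan-2-one
Product: 6 (R)-4-(3,4-dimethoxybenzyl)dihydrofuran-2(3H)-one
Conditions: H2 (3 atm), 10% Pd/C, EtOAc–EtOH, rt
Reagents that add atoms: none
Why: Heterogeneous hydrogenolysis of an aryl cyclopropane breaks a benzylic C–C bond, and of the two candidates only C1–C6 is also alpha to the lactone carbonyl (vicinal donor–acceptor bond), so it should cleave selectively, while C5 of the bicycle, which becomes C4 (R), is not touched.

Step 6
Reactants: 7 3-(benzyloxy)-4-methoxybenzyl alcohol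
Product: 8 3-(benzyloxy)-4-methoxybenzyl bromide
Conditions: PBr3 (0.4 equiv), Et2O, 0 °C; used promptly
Reagents that add atoms: phosphorus tribromide, BrP(Br)Br
Why: Conversion of a benzylic alcohol to the bromide by PBr3 at 0 °C should spare the benzyl and methyl aryl ethers.

Step 7
Reactants: 6 (R)-4-(3,4-dimethoxybenzyl)dihydrofuran-2(3H)-one; 8 3-(benzyloxy)-4-methoxybenzyl bromide
Product: 10 (3R,4R)-3-[3-(benzyloxy)-4-methoxybenzyl]-4-(3,4-dimethoxybenzyl)dihydrofuran-2(3H)-one, via lithium enolate 9 (not isolated)
Conditions: LiN(SiMe3)2 (1.1 equiv), THF, −78 °C; then 8, DMPU, −78 to −30 °C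
Reagents that add atoms: none
Why: SN2 alkylation of the lithium enolate of a 4-substituted gamma-butyrolactone by a reactive benzylic bromide should occur on the face anti to the C4 benzyl group, which sets C3 as R, trans to C4, and C4 is not acidic and keeps its configuration.

Step 8
Reactants: 10 (3R,4R)-3-[3-(benzyloxy)-4-methoxybenzyl]-4-(3,4-dimethoxybenzyl)dihydrofuran-2(3H)-one
Product: 11 Prestegane A, (3R,4R)-3-(3-hydroxy-4-methoxybenzyl)-4-(3,4-dimethoxybenzyl)dihydrofuran-2(3H)-one
Conditions: H2 (1 atm), 10% Pd/C, EtOAc–EtOH, rt
Reagents that add atoms: none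
Why: Hydrogenolysis of the benzyl aryl ether over palladium should free the phenol under neutral conditions that leave the lactone, the aryl methyl ethers and both stereocentres unchanged.

**Compound list**

1 | methyl (E)-3-(3,4-dimethoxyphenyl)acrylate | COC(=O)/C=C/c1ccc(OC)c(OC)c1 | starting material
2 | (E)-3-(3,4-dimethoxyphenyl)prop-2-en-1-ol | OC/C=C/c1ccc(OC)c(OC)c1 | intermediate
3 | (E)-3-(3,4-dimethoxyphenyl)allyl bromoacetate | BrCC(=O)OC/C=C/c1ccc(OC)c(OC)c1 | intermediate
4 | (E)-3-(3,4-dimethoxyphenyl)allyl diazoacetate | [N-]=[N+]=CC(=O)OC/C=C/c1ccc(OC)c(OC)c1 | intermediate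
5 | (1S,5R,6R)-6-(3,4-dimethoxyphenyl)-3-oxabicyclo[3.1.0]hexan-2-one (aryl exo) | O=C1OC[C@@H]2[C@@H](c3ccc(OC)c(OC)c3)[C@H]12 | intermediate
6 | (R)-4-(3,4-dimethoxybenzyl)dihydrofuran-2(3H)-one | O=C1OC[C@H](Cc2ccc(OC)c(OC)c2)C1 | intermediate
7 | 3-(benzyloxy)-4-methoxybenzyl alcohol | OCc1ccc(OC)c(OCc2ccccc2)c1 | starting material
8 | 3-(benzyloxy)-4-methoxybenzyl bromide | BrCc1ccc(OC)c(OCc2ccccc2)c1 | intermediate
9 | lithium enolate of 6, lithium (R)-3-(3,4-dimethoxybenzyl)-2,3-dihydrofuran-5-olate | [Li+].[O-]C1=C[C@@H](Cc2ccc(OC)c(OC)c2)CO1 | intermediate (not isolated)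
10 | (3R,4R)-3-[3-(benzyloxy)-4-methoxybenzyl]-4-(3,4-dimethoxybenzyl)dihydrofuran-2(3H)-one (trans) | COc1ccc(C[C@H]2C(=O)OC[C@@H]2Cc2ccc(OC)c(OC)c2)cc1OCc1ccccc1 | intermediate
11 | Prestegane A, (3R,4R)-3-(3-hydroxy-4-methoxybenzyl)-4-(3,4-dimethoxybenzyl)dihydrofuran-2(3H)-one | COc1ccc(C[C@H]2C(=O)OC[C@@H]2Cc2ccc(OC)c(OC)c2)cc1O | target

**Count**

Total steps: 8. Longest linear sequence: 7 (steps 1, 2, 3, 4, 5, 7, 8); step 6 is a one-step side branch.

**Steps most likely to fail**

Step 4. The carbene may add to the trans-disubstituted, electron-rich alkene with too little facial discrimination, or be lost to dimerisation before it cyclises. The fallback makes the same C3–C4 bond by enantioselective carbene insertion into a C–H bond instead of addition to an alkene. It sets out from 2. Hydrogenation of the alkene (H2, 5% Rh/Al2O3, EtOAc, rt) should give 3-(3,4-dimethoxyphenyl)propan-1-ol F1. Acylation under the conditions of step 2 should give 3-(3,4-dimethoxyphenyl)propyl bromoacetate F2, and the ditosylhydrazine procedure of step 3 should give 3-(3,4-dimethoxyphenyl)propyl diazoacetate F3. Rh2(MPPIM)4, in the antipode that delivers the R lactone, in refluxing CH2Cl2 should insert the carbene into the C–H bond at C2 of the propyl chain through a five-membered transition state. This is a known, gamma-lactone-selective and highly enantioselective reaction of 3-arylpropyl diazoacetates. The fallback comes back to the route at 6 and makes step 5 unnecessary.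

Step 5. Hydrogenolysis of the cyclopropane may stall, or break the other benzylic bond (C5–C6) and so lose the 4-benzyl pattern. The fallback replaces surface hydrogenolysis by ionic hydrogenation. It sets out from 5, which is treated with BF3·OEt2 and Et3SiH in CH2Cl2 at −20 to 0 °C. Lewis acid activation of the lactone carbonyl should heterolyse the donor–acceptor bond to a 3,4-dimethoxybenzylic cation, which takes hydride from the silane; the lactone enol then tautomerises. The regiochemistry is fixed electronically, and benzylic cations next to stereocentres in this lignan class are known to be reduced in this way without loss of the adjacent configuration. The fallback makes no new compound and comes back to the route at 6.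

Step 7. Proton exchange between product and enolate may lead to double alkylation and recovered lactone, and the labile benzylic bromide may decompose. The fallback replaces alkylation by an aldol addition followed by benzylic deoxygenation. It sets out from 6: the lithium enolate 9, generated as in step 7, is treated at −78 °C with commercial 3-(benzyloxy)-4-methoxybenzaldehyde (O=Cc1ccc(OC)c(OCc2ccccc2)c1). Addition anti to the C4 substituent should give (3S,4R)-3-{[3-(benzyloxy)-4-methoxyphenyl](hydroxy)methyl}-4-(3,4-dimethoxybenzyl)dihydrofuran-2(3H)-one F4 as a mixture of carbinol epimers, with the target's trans ring arrangement. Hydrogenolysis (H2, 10% Pd/C, EtOAc–AcOH, rt) should then remove both the benzylic hydroxyl, which is para to a methoxy group, and the O-benzyl group. The fallback comes back to the route at 11 and skips 10.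

**Further compounds**

F1 | step 4 | 3-(3,4-dimethoxyphenyl)propan-1-ol | OCCCc1ccc(OC)c(OC)c1
F2 | step 4 | 3-(3,4-dimethoxyphenyl)propyl bromoacetate | BrCC(=O)OCCCc1ccc(OC)c(OC)c1
F3 | step 4 | 3-(3,4-dimethoxyphenyl)propyl diazoacetate | [N-]=[N+]=CC(=O)OCCCc1ccc(OC)c(OC)c1
F0 | step 5 | none | none
F4 | step 7 | (3S,4R)-3-{[3-(benzyloxy)-4-methoxyphenyl](hydroxy)methyl}-4-(3,4-dimethoxybenzyl)dihydrofuran-2(3H)-one, carbinol epimers | COc1ccc(C(O)[C@H]2C(=O)OC[C@@H]2Cc2ccc(OC)c(OC)c2)cc1OCc1ccccc1
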